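**Retrosynthetic overview**
1. Target 8 ⇐ 7: the two CH2OH groups are the carbonyls of a 10-membered cyclic diester; hydride cleavage frees 8 and the chiral diol.
2. 7 ⇐ 4: one-pot oxidative cascade on a diol-tethered bis-sinapate; intramolecular C8–C8' coupling closes the 10-membered dilactone, then water bridges C7 and C7' to close the tetrahydrofuran.
3. 4 ⇐ two molecules of sinapic acid 1 + trans-cyclohexane-1,2-diyldimethanol 2 (double esterification).
4. Ring order: macrocyclic dilactone first (C–C bond), tetrahydrofuran second (two C–O bonds), both in step 2; the macrocycle is opened again in step 3.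

Assumption: the facial bias imposed by the tether in step 2 comes from a strain model of the 10-membered ring, not from experiment; the two enantiomers of the diol are equally available, and the one used in step 1 is chosen so that the (2R,3R,4R,5R)-tetrahydrofuran 7 is formed as the major diastereomer.

**Step 1**
Reactants: 1 sinapic acid (2.4 equiv); 2 trans-cyclohexane-1,2-diyldimethanol, as the enantiomer that leads to (2R,3R,4R,5R)-7
Product: 4 trans-cyclohexane-1,2-diylbis(methylene) bis[(E)-sinapate], via mono-sinapate ester 3 (not isolated)
Conditions: PPh3, DIAD (2.6 equiv each, DIAD added slowly), THF, 0 °C → rt, 16 h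
Reagents that add atoms: none
Why: Mitsunobu esterification, in which the carboxylic acid (pKa about 4.5) is the only pronucleophile acidic enough to be engaged quickly, so the phenol flanked by two methoxy groups is left alone; the primary carbinol carbons are not stereogenic, so the stereocentres of the tether are untouched.

**Step 2**
Reactants: 4 trans-cyclohexane-1,2-diylbis(methylene) bis[(E)-sinapate]
Product: 7 macrocyclic dilactone of the all-trans (2R,3R,4R,5R)-2,5-diaryltetrahydrofuran-3,4-dicarboxylic acid, via bis(quinone methide) macrocycle 5 (not isolated), via hydroxy quinone methide 6 (not isolated)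
Conditions: FeCl3·6H2O (2.2 equiv), acetone/H2O 4:1, 2 mM, 0 °C → rt, 12 h, dark
Reagents that add atoms: water, O
Why: Proposed new method: an oxidative phenol (β–β radical) coupling followed by a quinone methide hydration and 1,6-oxa-addition cascade, in which FeCl3 oxidises both phenols to phenoxyl radicals, the 1,4-diol tether holds the two sinapoyl units face to face so that C8–C8' coupling is intramolecular and closes the 10-membered ring as 5, water adds to one quinone methide and the new benzylic OH adds to the other (5-exo) to close the tetrahydrofuran; C3/C4 are set in the C–C coupling, where only the like (C2-symmetric) pairing allows a staggered new bond with both s-cis ester arms parallel and the rigid diequatorial tether of the appropriate handedness (CH2–C–C–CH2 torsion about 60° in magnitude) fits the extended, low-strain ring of the (3R,4R) pairing, while C2/C5 are set under thermodynamic control because the 4-hydroxybenzyl ether bonds reopen reversibly through the quinone methide in the acidic medium and settle in the all-trans ring; the closest known chemistry is the FeCl3 oxidative β–β dimerisation of sinapate esters in aqueous acetone, which gives 2,5-diaryltetrahydrofuran-3,4-diesters by water capture of the bis(quinone methide), combined with diol-tethered head-to-head coupling of bis-cinnamates.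

**Step 3**
Reactants: 7 macrocyclic dilactone of the all-trans (2R,3R,4R,5R)-2,5-diaryltetrahydrofuran-3,4-dicarboxylic acid
Product: 8 [(2R,3S,4S,5R)-2,5-bis(4-hydroxy-3,5-dimethoxyphenyl)tetrahydrofuran-3,4-diyl]dimethanol
Conditions: i-Bu2AlH (10 equiv), THF/toluene, −78 → 0 °C; aq. potassium sodium tartrate (KNaC4H4O6)
Reagents that add atoms: none
Why: Ester-to-alcohol hydride reduction with i-Bu2AlH, as used for sinapate esters that carry a free phenol, cuts both ester C–O bonds of the dilactone, which releases the diol tether and turns both carbonyls into CH2OH without touching the four ring stereocentres (the 3,4 descriptors change from R to S only through CIP priorities).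

**Compound list**
1 | sinapic acid, (E)-3-(4-hydroxy-3,5-dimethoxyphenyl)prop-2-enoic acid | COc1cc(/C=C/C(=O)O)cc(OC)c1O | starting material
2 | cyclohexane-1,2-diyldimethanol (trans, C2-symmetric; one enantiomer, drawn without its configuration here and in all of its esters) | OCC1CCCCC1CO | starting material
3 | [trans-2-(hydroxymethyl)cyclohexyl]methyl (E)-sinapate (mono-ester, not isolated) | COc1cc(/C=C/C(=O)OCC2CCCCC2CO)cc(OC)c1O | intermediate
4 | trans-cyclohexane-1,2-diylbis(methylene) bis[(E)-3-(4-hydroxy-3,5-dimethoxyphenyl)prop-2-enoate] | COc1cc(/C=C/C(=O)OCC2CCCCC2COC(=O)/C=C/c3cc(OC)c(O)c(OC)c3)cc(OC)c1O | intermediate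
5 | 10-membered cyclic diester of (2S,3S)-2,3-bis[(3,5-dimethoxy-4-oxocyclohexa-2,5-dien-1-ylidene)methyl]butanedioic acid and diol 2 (bis(quinone methide), not isolated) | O=C1C(OC)=CC(=C[C@H]2[C@H](C=C3C=C(OC)C(=O)C(OC)=C3)C(=O)OCC4CCCCC4COC2=O)C=C1OC | intermediate
6 | same 10-membered diester after addition of water to one arm: (2R)-2-[(R)-hydroxy(4-hydroxy-3,5-dimethoxyphenyl)methyl]-(3S)-3-[(3,5-dimethoxy-4-oxocyclohexa-2,5-dien-1-ylidene)methyl]butanedioate of diol 2 (not isolated) | COc1cc([C@H](O)[C@H]2[C@H](C=C3C=C(OC)C(=O)C(OC)=C3)C(=O)OCC4CCCCC4COC2=O)cc(OC)c1O | intermediate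
7 | 10-membered cyclic diester of (2R,3R,4R,5R)-2,5-bis(4-hydroxy-3,5-dimethoxyphenyl)tetrahydrofuran-3,4-dicarboxylic acid (all-trans) and diol 2 | COc1cc([C@@H]2O[C@@H](c3cc(OC)c(O)c(OC)c3)[C@H](C(=O)OCC4CCCCC4CO5)[C@H]2C5=O)cc(OC)c1O | intermediate
8 | [(2R,3S,4S,5R)-2,5-bis(4-hydroxy-3,5-dimethoxyphenyl)tetrahydrofuran-3,4-diyl]dimethanol (all-trans) | COc1cc([C@@H]2O[C@@H](c3cc(OC)c(O)c(OC)c3)[C@H](CO)[C@H]2CO)cc(OC)c1O | target

**Totals**
Total step count: 3. Longest linear sequence: 3 steps (1 → 4 → 7 → 8).

**Steps most likely to fail**

Step 2 (highest risk). The cascade is unprecedented in tethered form. Possible failures are intermolecular coupling, low induction by the tether, capture of the bis(quinone methide) by the electron-rich aryl ring (aryldihydronaphthalene), or over-oxidation of the product phenols. Because the tether is chiral, minor isomers of 7 are diastereomers and can be removed by chromatography or crystallisation, so the enantiopurity of 8 does not depend on perfect induction. Fallback, which separates C–C from C–O bond formation: starting from 4 (made with whichever enantiomer of diol 2 leads to the required cyclobutane configuration), irradiation (365 nm, dilute MeCN) gives tether-controlled intramolecular head-to-head [2+2] photocycloaddition to the all-trans cyclobutane dilactone F1, a known mode for diol-tethered bis-cinnamates. Treatment of this bis-phenol with FeCl3·6H2O in aqueous acetone then cleaves the electron-rich C7–C7' bond oxidatively and returns to the route at 5, which goes on to 7 in the same flask.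

Step 1. The 1,4-diol can cyclodehydrate to the bicyclic ether under Mitsunobu activation, some phenol O-alkylation is possible, and Ph3PO removal from a polar bis-phenol can be tedious. Fallback, which builds the cinnamate C=C bond on the tether instead of esterifying a preformed acid: starting from 2, Meldrum's acid (2.2 equiv, toluene, 100 °C) gives the bis(hydrogen malonate) F2. Knoevenagel–Doebner condensation of it with syringaldehyde (2.2 equiv, pyridine, cat. piperidine, 70 °C, loss of CO2) returns to the route at 4.

Step 3. Aluminium phenoxides para to the benzylic ether carbons could open the tetrahydrofuran through a quinone methide that then captures hydride (over-reduced open-chain product), or reduction could stop at lactols. Fallback, which switches off the phenols first: starting from 7, TBSCl/imidazole/DMF gives the bis(tert-butyldimethylsilyl) ether F3. LiAlH4 (THF, 0 °C) then gives the bis-silylated diol F4, and Bu4NF in THF returns to the route at 8.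

**Further compounds**
F1 | step 2 | all-trans cyclobutane dilactone: 10-membered cyclic diester of 3,4-bis(4-hydroxy-3,5-dimethoxyphenyl)cyclobutane-1,2-dicarboxylic acid and diol 2 | COc1cc([C@@H]2[C@@H](c3cc(OC)c(O)c(OC)c3)[C@H](C(=O)OCC4CCCCC4CO5)[C@H]2C5=O)cc(OC)c1O
F2 | step 1 | bis(hydrogen malonate): 3,3'-[trans-cyclohexane-1,2-diylbis(methyleneoxy)]bis(3-oxopropanoic acid) | OC(=O)CC(=O)OCC1CCCCC1COC(=O)CC(=O)O
F3 | step 3 | bis(tert-butyldimethylsilyl) ether of 7 | COc1cc([C@@H]2O[C@@H](c3cc(OC)c(O[Si](C)(C)C(C)(C)C)c(OC)c3)[C@H](C(=O)OCC4CCCCC4CO5)[C@H]2C5=O)cc(OC)c1O[Si](C)(C)C(C)(C)C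
F4 | step 3 | bis-silylated diol: bis(tert-butyldimethylsilyl) ether of 8 | COc1cc([C@@H]2O[C@@H](c3cc(OC)c(O[Si](C)(C)C(C)(C)C)c(OC)c3)[C@H](CO)[C@H]2CO)cc(OC)c1O[Si](C)(C)C(C)(C)C
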